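**Retrosynthetic overview**
- Target 27 ← Luche reduction of 2-ketone 26 ← ring C (seven-membered) closed last by intramolecular Friedel–Crafts acylation (C12–C13), after a furan is attached to C1 of ring A enone 21.
- Ring A enone 21 ← key step: one-carbon ring expansion (radical 1,2-acyl shift ending in desaturation) of the A-nor cyclopentanone 20, which comes from Dieckmann closure and iodomethylation of lactone 18.
- Ring B of 18 ← Mukaiyama–Michael addition at C9 of enone 12 ← allylic oxidation ← spiro-lactone 11 ← enantioselective Diels–Alder of diene 6 with 2-substituted acrolein 8 (sets C5 and C10).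
- Order of ring formation: ring B → γ-lactone → A-nor five-membered ring → ring A (expansion) → furan attached → ring C.

Assumption: clerodane numbering (C-1 to C-20) is used for all intermediates, α is the face of C-19/C-20 and β the face of H-10. The (S)-oxazaborolidinium catalyst is taken to give the enantiomer drawn; if the facial sense is opposite, its mirror image is used.

**Route**

Step 1
Reactants: 1 2-methylbut-1-en-3-yne
Product: 3 (1E)-1-iodo-2,3-dimethylbuta-1,3-diene, via alkenylalane 2 (not isolated)
Conditions: AlMe3 (2 equiv), Cp2ZrCl2 (20 mol%), CH2Cl2, 0 °C to rt; then I2, THF, −30 °C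
Reagents that add atoms: trimethylaluminium C[Al](C)C; iodine II
Why: Zirconium-catalysed Negishi methylalumination adds Me and Al syn across the alkyne with Me on the internal carbon, and iodinolysis with retention gives the E-dienyl iodide.

Step 2
Reactants: 3 (1E)-1-iodo-2,3-dimethylbuta-1,3-diene; 4 methyl bromoacetate
Product: 6 methyl (3E)-4,5-dimethylhexa-3,5-dienoate, via Reformatsky reagent 5 (not isolated)
Conditions: Zn dust, THF, 40 °C; then 3, Pd2(dba)3 (2 mol%), XPhos (8 mol%), THF, rt
Reagents that add atoms: none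
Why: Negishi-type cross-coupling of the zinc ester enolate BrZnCH2CO2Me with the alkenyl iodide on zerovalent palladium proceeds with retention of the E geometry and, being neutral, leaves the β,γ-unsaturation unconjugated.

Step 3
Reactants: 7 methyl 4-oxobutanoate
Product: 8 methyl 3-formylbut-3-enoate
Conditions: 37% aq. CH2O, pyrrolidine (10 mol%), propanoic acid (10 mol%), i-PrOH, 45 °C
Reagents that add atoms: formaldehyde C=O
Why: Amine-catalysed Mannich condensation–elimination (organocatalytic α-methylenation of an aldehyde) converts the aldehyde α-CH2 into the 2-substituted acrolein.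

Step 4
Reactants: 6 methyl (3E)-4,5-dimethylhexa-3,5-dienoate; 8 methyl 3-formylbut-3-enoate
Product: 11 methyl 2-(7,8-dimethyl-3-oxo-2-oxaspiro[4.5]dec-7-en-6-yl)acetate (lactone CH2O cis to the ring arm), via adduct aldehyde 9 (not isolated), via hydroxy diester 10 (not isolated)
Conditions: (S)-1-(2-methylphenyl)-3,3-diphenyltetrahydro-1H,3H-pyrrolo[1,2-c][1,3,2]oxazaborole (20 mol%), Tf2NH (20 mol%), CH2Cl2, −78 °C; then NaBH4, MeOH, −78 to 0 °C; then TsOH (cat.), rt
Reagents that add atoms: none
Why: Enantioselective Diels–Alder reaction under Corey oxazaborolidinium catalysis goes through the "ortho", formyl-endo transition state, which sets quaternary C5 and C10 with C-19 cis to the C10 arm (the later trans-decalin relationship); borohydride reduction and γ-lactonisation then fix the 18,19-olide orientation.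

Step 5
Reactants: 11 spiro-lactone ester
Product: 12 methyl 2-(7,8-dimethyl-3,9-dioxo-2-oxaspiro[4.5]dec-7-en-6-yl)acetate
Conditions: CrO3, 3,5-dimethylpyrazole, CH2Cl2, −20 °C
Reagents that add atoms: chromium trioxide O=[Cr](=O)=O
Why: Chromium trioxide–dimethylpyrazole allylic oxidation converts the only ring allylic methylene (C7) of the tetrasubstituted alkene into the enone carbonyl.

Step 6
Reactants: 12 enone; 13 tert-butyl acetate
Product: 16 methyl 2-[7-(2-tert-butoxy-2-oxoethyl)-7,8-dimethyl-3,9-dioxo-2-oxaspiro[4.5]decan-6-yl]acetate (C9: Me α, CH2CO2t-Bu β; C8: Me α), via ketene silyl acetal 14 (not isolated), via silyl enol ether 15 (not isolated)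
Conditions: 13, LiN(iPr)2, TBSCl, THF–DMPU, −78 °C to rt; then 12, Tf2NH (5 mol%), CH2Cl2, −78 to −20 °C; then Bu4NF, AcOH, THF, 0 °C
Reagents that add atoms: none
Why: Mukaiyama–Michael addition occurs axially and anti to the pseudoaxial C10 arm, creating quaternary C9 with the new arm trans to the C10 arm, and fluoride desilylation with equilibration places the C8 methyl equatorial (α).

Step 7
Reactants: 16 keto triester
Product: 18 7α-acetate of 16 (ketone replaced by axial OAc), via 7α-alcohol 17 (not isolated)
Conditions: LiBH(s-Bu)3, THF, −78 °C; then Ac2O, DMAP, −78 °C to rt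
Reagents that add atoms: acetic anhydride CC(=O)OC(C)=O
Why: Hindered-hydride ketone reduction comes from the β face because the α face is blocked by the axial C-19 and C-20 groups, giving the axial 7α-alkoxide, which is acetylated in the same flask.

Step 8
Reactants: 18 7α-acetate
Product: 20 A-nor tricyclic 4-(iodomethyl) β-keto lactone (cyclopentanone C1–C2–C4–C5–C10 trans-fused to ring B, cis-fused to the γ-lactone), via β-keto lactone 19 (not isolated)
Conditions: LiN(SiMe3)2 (1.2 equiv), THF, −78 to 0 °C; then CH2I2, DMPU, 0 °C to rt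
Reagents that add atoms: diiodomethane ICI
Why: Dieckmann condensation of the most acidic site (lactone α-CH2, C4) onto the C10 methyl ester (tert-butyl ester and hindered acetate untouched) is followed by C-alkylation of the β-keto lactone enolate; the C4 configuration is dictated by the cis-fusion of the two five-membered rings.

Step 9
Reactants: 20 iodomethyl β-keto lactone
Product: 21 tert-butyl 7α-acetoxy-2-oxo-13,14,15,16-tetranorclerod-3-en-18,19-olid-12-oate (trans-decalin ring A enone butenolide)
Conditions: Co(dmgH)2(py)Cl (10 mol%), i-Pr2NEt (2 equiv), MeCN, blue LEDs, rt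
Reagents that add atoms: none
Why: Proposed new method: monovalent cobalt (formed photochemically with the amine) displaces iodide, light-induced Co–C homolysis gives the primary radical, which has no β-hydrogen and so cannot be desaturated but adds 3-exo to the strained cyclopentanone carbonyl and β-fragments (1,2-acyl shift, five- to six-membered ring) to the tertiary lactone-stabilised C4 radical, which recombines with divalent cobalt and loses the new C3–H by dehydrocobaltation to give the C3=C4 ene-dione, the cobalt hydride being deprotonated by the amine to close a redox-neutral cycle; the closest known reactions are the tin hydride Dowd–Beckwith ring expansion and cobaloxime-catalysed photochemical dehydrohalogenation of alkyl iodides.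

Step 10
Reactants: 21 ring A enone; 22 furan
Product: 23 1β-(furan-2-yl) derivative of 21 (H-1 α)
Conditions: Mn(OAc)3·2H2O (2.2 equiv), furan (30 equiv), AcOH, sealed tube, 60 °C
Reagents that add atoms: none
Why: Trivalent manganese enolisation at the only enolisable site (C1) gives the α′-keto radical, which adds to furan C2 and is oxidised and rearomatised (Mn(OAc)3-mediated α′-arylation of enones), and C1 equilibrates to the equatorial β-furyl epimer.

Step 11
Reactants: 23 furyl enone tert-butyl ester
Product: 26 2-oxo precursor (2-dehydro target, ring C closed), via carboxylic acid 24 (not isolated), via acid chloride 25 (not isolated)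
Conditions: CF3CO2H, CH2Cl2, 0 °C; then (COCl)2, DMF (cat.), CH2Cl2, 0 °C; then SnCl4, CH2Cl2 (0.005 M), −78 to −20 °C
Reagents that add atoms: none
Why: After tert-butyl ester cleavage and acid chloride formation, intramolecular Friedel–Crafts acylation at furan C3 (the only position the equatorial C9 arm can reach) closes the seven-membered ring between two pre-set equatorial bonds, high dilution suppressing intermolecular acylation at the free α-position.

Step 12
Reactants: 26 2-oxo precursor
Product: 27 target CNP0182929.1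
Conditions: NaBH4, CeCl3·7H2O, MeOH, −78 °C
Reagents that add atoms: none
Why: Luche 1,2-reduction delivers hydride axially from the β face of the enone carbonyl to give the equatorial 2α-alcohol trans to the C1 substituent, while the furyl ketone (a vinylogous ester), lactone and acetate are untouched.

**Compound list**
1 | 2-methylbut-1-en-3-yne | C=C(C)C#C | starting material
2 | dimethyl[(1E)-2,3-dimethylbuta-1,3-dien-1-yl]alane | C=C(C)/C(C)=C/[Al](C)C | intermediate
3 | (1E)-1-iodo-2,3-dimethylbuta-1,3-diene | C=C(C)/C(C)=C/I | intermediate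
4 | methyl bromoacetate | COC(=O)CBr | starting material
5 | bromo(2-methoxy-2-oxoethyl)zinc | COC(=O)C[Zn]Br | intermediate
6 | methyl (3E)-4,5-dimethylhexa-3,5-dienoate | C=C(C)/C(C)=C/CC(=O)OC | intermediate
7 | methyl 4-oxobutanoate | COC(=O)CCC=O | starting material
8 | methyl 3-formylbut-3-enoate | COC(=O)CC(=C)C=O | intermediate
9 | methyl 2-[1-formyl-2-(2-methoxy-2-oxoethyl)-3,4-dimethylcyclohex-3-en-1-yl]acetate, formyl cis to the ring arm | CC1=C(C)[C@@H](CC(=O)OC)[C@](C=O)(CC(=O)OC)CC1 | intermediate
10 | methyl 2-[1-(hydroxymethyl)-2-(2-methoxy-2-oxoethyl)-3,4-dimethylcyclohex-3-en-1-yl]acetate, same configuration | CC1=C(C)[C@@H](CC(=O)OC)[C@](CO)(CC(=O)OC)CC1 | intermediate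
11 | methyl 2-(7,8-dimethyl-3-oxo-2-oxaspiro[4.5]dec-7-en-6-yl)acetate, C-19 (α) cis to the C10 arm, H-10 β | CC1=C(C)[C@@H](CC(=O)OC)[C@@]2(COC(=O)C2)CC1 | intermediate
12 | methyl 2-(7,8-dimethyl-3,9-dioxo-2-oxaspiro[4.5]dec-7-en-6-yl)acetate (C7 enone) | O=C1C[C@]2(COC(=O)C2)[C@H](CC(=O)OC)C(C)=C1C | intermediate
13 | tert-butyl acetate | CC(=O)OC(C)(C)C | starting material
14 | tert-butyl[(1-tert-butoxyethenyl)oxy]dimethylsilane | C=C(OC(C)(C)C)O[Si](C)(C)C(C)(C)C | intermediate
15 | C7 tert-butyldimethylsilyl enol ether of 16 (C7=C8) | CC(C)(C)[Si](C)(C)OC1=C(C)[C@](C)(CC(=O)OC(C)(C)C)[C@@H](CC(=O)OC)[C@@]2(COC(=O)C2)C1 | intermediate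
16 | methyl 2-[7-(2-tert-butoxy-2-oxoethyl)-7,8-dimethyl-3,9-dioxo-2-oxaspiro[4.5]decan-6-yl]acetate (9α-Me, 9β-CH2CO2t-Bu, 8α-Me, H-10 β) | O=C1C[C@]2(COC(=O)C2)[C@H](CC(=O)OC)[C@@](C)(CC(=O)OC(C)(C)C)[C@@H]1C | intermediate
17 | 7α-alcohol of 16 (axial OH) | O[C@@H]1C[C@]2(COC(=O)C2)[C@H](CC(=O)OC)[C@@](C)(CC(=O)OC(C)(C)C)[C@@H]1C | intermediate
18 | 7α-acetate of 17 | CC(=O)O[C@@H]1C[C@]2(COC(=O)C2)[C@H](CC(=O)OC)[C@@](C)(CC(=O)OC(C)(C)C)[C@@H]1C | intermediate
19 | A-nor tricyclic β-keto lactone (C2 ketone in the ring C1–C2–C4–C5–C10, lactone cis-fused at C4–C5, H-4 cis to C6) | CC(=O)O[C@@H]1C[C@@]23COC(=O)[C@@H]2C(=O)C[C@@H]3[C@@](C)(CC(=O)OC(C)(C)C)[C@@H]1C | intermediate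
20 | 4-(iodomethyl) derivative of 19 | CC(=O)O[C@@H]1C[C@@]23COC(=O)[C@]2(CI)C(=O)C[C@@H]3[C@@](C)(CC(=O)OC(C)(C)C)[C@@H]1C | intermediate
21 | tert-butyl 7α-acetoxy-2-oxo-13,14,15,16-tetranorclerod-3-en-18,19-olid-12-oate (H-10 β, 5α-CH2O, 8α-Me, 9α-Me) | CC(=O)O[C@@H]1C[C@@]23COC(=O)C2=CC(=O)C[C@@H]3[C@@](C)(CC(=O)OC(C)(C)C)[C@@H]1C | intermediate
22 | furan | c1ccoc1 | starting material
23 | 1β-(furan-2-yl) derivative of 21 (H-1 α) | CC(=O)O[C@@H]1C[C@@]23COC(=O)C2=CC(=O)[C@@H](c2ccco2)[C@@H]3[C@@](C)(CC(=O)OC(C)(C)C)[C@@H]1C | intermediate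
24 | C12 carboxylic acid from 23 | CC(=O)O[C@@H]1C[C@@]23COC(=O)C2=CC(=O)[C@@H](c2ccco2)[C@@H]3[C@@](C)(CC(=O)O)[C@@H]1C | intermediate
25 | C12 acid chloride from 24 | CC(=O)O[C@@H]1C[C@@]23COC(=O)C2=CC(=O)[C@@H](c2ccco2)[C@@H]3[C@@](C)(CC(=O)Cl)[C@@H]1C | intermediate
26 | 2-oxo precursor: 7α-acetoxy-2,12-dioxo-1,16-cyclo-clerodane furan 18,19-olide (2-dehydro target) | CC(=O)O[C@@H]1C[C@@]23COC(=O)C2=CC(=O)[C@H]2c4occc4C(=O)C[C@@](C)([C@@H]1C)[C@@H]23 | intermediate
27 | CNP0182929.1: 7α-acetoxy-2α-hydroxy-12-oxo-1,16-cyclo-clerodane furan 18,19-olide (H-1 α, H-10 β, 5α-CH2O, 8α-Me, 9α-Me) | CC(=O)O[C@@H]1C[C@@]23COC(=O)C2=C[C@H](O)[C@H]2c4occc4C(=O)C[C@@](C)([C@@H]1C)[C@@H]23 | target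

**Step count and risk**
Total step count: 12. Longest linear sequence: 11 steps (steps 1, 2 and 4 to 12; step 3 is a one-step side branch).

Steps most likely to fail:

Step 9 (the proposed cobalt-mediated ring expansion–desaturation). The fallback sets out from compound 20 and comes back at compound 21 using known chemistry only. The classical Dowd–Beckwith ring expansion (Bu3SnH, AIBN, benzene, 80 °C, slow addition) gives the saturated ring-expanded keto lactone F3. Dehydrogenation of this 1,4-dicarbonyl with IBX (DMSO, 80 °C), or α-selenenylation followed by oxidative elimination, then introduces the C3=C4 double bond that is conjugated to both carbonyls.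

Step 6 (Mukaiyama–Michael addition to a hindered tetrasubstituted enone). The fallback sets out from compound 12 and comes back at compound 16. Hosomi–Sakurai conjugate allylation (allyltrimethylsilane, TiCl4, CH2Cl2, −78 °C), a smaller and more reactive nucleophile with the same facial preference, gives the allyl ketone F1. Oxidative cleavage of its terminal alkene (RuCl3 cat., NaIO4) gives the carboxylic acid F2, which is esterified with tert-butyl 2,2,2-trichloroacetimidate (BF3·OEt2 cat.) to 16.

Step 10 (intermolecular radical furylation next to an ene-dione, with risk of over-oxidation or acetoxylation). The fallback sets out from compound 21 and comes back at compound 23. Kinetic enolisation and silylation (LiN(SiMe3)2, Me3SiCl, THF, −78 °C) gives the silyl dienol ether F4, which is arylated with (furan-2-yl)(mesityl)iodonium triflate under Cu(OTf)2 catalysis (CH2Cl2, rt) in a polar rather than radical C1–C16 bond formation.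

**Further compounds**
F1 | step 6 | allyl ketone: methyl 2-[7,8-dimethyl-3,9-dioxo-7-(prop-2-en-1-yl)-2-oxaspiro[4.5]decan-6-yl]acetate | O=C1C[C@]2(COC(=O)C2)[C@H](CC(=O)OC)[C@@](C)(CC=C)[C@@H]1C
F2 | step 6 | carboxylic acid: 2-[6-(2-methoxy-2-oxoethyl)-7,8-dimethyl-3,9-dioxo-2-oxaspiro[4.5]decan-7-yl]acetic acid | O=C1C[C@]2(COC(=O)C2)[C@H](CC(=O)OC)[C@@](C)(CC(=O)O)[C@@H]1C
F3 | step 9 | saturated keto lactone: 3,4-dihydro derivative of 21 with the lactone cis-fused at C4–C5 | CC(=O)O[C@@H]1C[C@@]23COC(=O)[C@@H]2CC(=O)C[C@@H]3[C@@](C)(CC(=O)OC(C)(C)C)[C@@H]1C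
F4 | step 10 | silyl dienol ether: 2-(trimethylsilyloxy)-1,3-diene derived from 21 | CC(=O)O[C@@H]1C[C@@]23COC(=O)C2=CC(O[Si](C)(C)C)=C[C@@H]3[C@@](C)(CC(=O)OC(C)(C)C)[C@@H]1C
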